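Percent of the starting material charged is the unit of every reading, so runs at different charges lie side by side.

| setting | west | south-west | flask |
|---|---|---|---|
| starting material | 0.28 M | 0.44 M | 0.20 M |
| remark | run made earlier | run made earlier |  |
| time |  |  | 2.0 min |

- west (time / s: isomer of the product / %, target / %): 10.0: 80, 17; 15.0: 81, 19; 25.0: 78, 21; 40.0: 76, 24; 80.0: 65, 35; 120: 58, 39
- south-west (time / s: isomer of the product / %, target / %): 20.0: 82, 21; 40.0: 76, 25; 60.0: 68, 27; 80.0: 66, 32; 90.0: 62, 34; 120: 60, 41

(each reading ± 2 percentage points)



- share of isomer of the product in isomer of the product plus target at 0.040 s
- share of isomer of the product in isomer of the product plus target at 2.0 min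
- which of isomer of the product and target there is more of at 2.0 min

1. Balance of the starting material, the limiting reagent: at 120 s isomer of the product plus target make 97.0% in the west run and 101% in the south-west run. The balance closes within the scatter, so define s as isomer of the product over isomer of the product plus target.

2. Two ways to the isomer at 2.0 min, the time of the last readings. Read directly, it averages 59.0%. Taken as what the target readings leave in the balance, it averages 60.0%. These are different readings, and they agree within the scatter. The new flask's 0.20 M lies lower than either run, so using these values there is an extrapolation in charge.

3. In the west run, s falls from 82.5% to 59.8%, giving 0.00292 s⁻¹. In the south-west run, s falls from 79.6% to 59.4%, giving 0.00293 s⁻¹. Their mean is λ = 0.00293 s⁻¹, the share-loss constant: the fractional fall of s per second.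

4. Own reckoning: running λ back from the first readings gives an opening share S of 84.7%, an extrapolation past the first reading. The time 0.040 s is far shorter than 1/λ, so this reckoning puts s there at S, assuming that the opening share already holds before the first reading. Forward, S·exp(−λt) gives 59.6% at 2.0 min, more than the target's share.

5. The forecast, resting on the view that “the behaviour looks independent of concentration”, gives 85%, 60% and isomer of the product in the lead.

The new flask gives 84.8% at 0.040 s and 60.2% at 2.0 min, with isomer of the product ahead, 60.2% to 39.8%.

    other conformer → isomer of the product (k = 3.90 s⁻¹)
    starting material ⇌ other conformer, settled at all times (K = 0.300)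
    starting material → target (k = 0.210 s⁻¹)
    target ⇌ isomer of the product (K = 0.150, k = 4.60 × 10⁻⁴ s⁻¹)

In the new flask, target's loss to isomer of the product, forward rate alone, has a half-life of 25 min, longer than 2.0 min. The backward turnover of that step, isomer of the product to target, is 1683% of the forward one. S and λ put s at 59.6% for this flask, against 60.2%. The same reckoning gives 59.6% for a second flask, charged with 0.34 M of starting material, which holds 60.2% at 2.0 min.

Readings and results were computed with made-up constants; scatter was added.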